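**Retrosynthetic overview**

1. Numbering follows the labdane skeleton: ring A = C1–C5 and C10, ring B = C5–C10, C17 = carboxyl carbon on C8, C11–C14 and C16 = side chain on C9, C18/C19 on C4, C20 on C10. The acid is cut at C8–C17 (carbonylation of a C7=C8 enol triflate) and the side chain at C9–C11 (B-alkyl Suzuki coupling, with C9–H then set by hydroboration).
2. Ring A is cut at C2=C3 and C10–C1: a Michael–Wittig annulation of a ring B dienolate with vinyltriphenylphosphonium bromide, whose two carbons become C1 and C2.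
3. Feature that allows this: in ring B the methyl-bearing C10 (α to the C9 carbonyl) and the non-enolizable C3 aldehyde on quaternary C4 stand 1,4 to each other across C5, and the C7=C8 double bond leaves C10 as the only enolate carbon.
4. C4–C5 comes from a Mukaiyama–Michael addition to (R)-carvone, whose isopropenyl group fixes C5 and is then cut out; C13 comes from the (S)-Roche ester.
5. Ring order: ring B is taken from carvone; ring A is closed second and last, in the key step.

Key step: step 4

Remark: compounds 3 to 6 are carried as mixtures of epimers at C10; this centre becomes planar in 7 and is set in step 4.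

**Route**

Step 1
Reactants: 1 (R)-carvone; 2 2-methyl-1-(trimethylsilyloxy)prop-1-ene
Product: 3 2-methyl-2-[(1R,5R)-2-methyl-3-oxo-5-(prop-1-en-2-yl)cyclohexyl]propanal (C10 epimers)
Conditions: TiCl4, CH2Cl2, −78 °C; then H2O
Reagents that add atoms: none
Why: Mukaiyama–Michael addition in which the TiCl4-activated enone should be attacked at C5 by the enol silane on the face opposite to the isopropenyl group (axial attack anti to the C7 substituent, as in other Lewis acid conjugate additions to carvone), which sets C5 and builds quaternary C4 with the C3 aldehyde in the same event.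

Step 2
Reactants: 3 2-methyl-2-[(1R,5R)-2-methyl-3-oxo-5-(prop-1-en-2-yl)cyclohexyl]propanal
Product: 6 (5R)-6-methyl-5-(2-methyl-1-oxopropan-2-yl)cyclohex-2-en-1-one (C10 epimers), via methoxy hydroperoxide 4 (not isolated), via acetate 5 (not isolated)
Conditions: O3, CH2Cl2/MeOH, −78 °C; then Ac2O, Et3N, DMAP, 0 °C → rt; then DBU, 0 °C → rt
Reagents that add atoms: none
Why: Ozonolysis in methanol turns the only alkene into an α-methoxy hydroperoxide, acetylation of which triggers a Criegee rearrangement to the C7 acetate, and E1cB elimination of this β-acetoxy ketone gives the C7=C8 enone, so the stereocontrol element is excised without touching C5.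

Step 3
Reactants: 6 (5R)-6-methyl-5-(2-methyl-1-oxopropan-2-yl)cyclohex-2-en-1-one
Product: 7 2-methyl-2-[(1R)-2-methyl-3-(trimethylsilyloxy)cyclohexa-2,4-dien-1-yl]propanal
Conditions: Me3SiOTf, Et3N, CH2Cl2, 0 °C
Reagents that add atoms: trimethylsilyl trifluoromethanesulfonate, C[Si](C)(C)OS(=O)(=O)C(F)(F)F
Why: Soft enolization of a cyclohex-2-enone (O-silylation, then removal of the α'-proton at C10 by the amine) should give the cross-conjugated 2-silyloxy diene, in which both C10 epimers converge and the enolate position is fixed at C9–C10, while the aldehyde has no α-hydrogen to lose.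

Step 4
Reactants: 7 2-methyl-2-[(1R)-2-methyl-3-(trimethylsilyloxy)cyclohexa-2,4-dien-1-yl]propanal; 8 vinyltriphenylphosphonium bromide
Product: 11 (4aS,8aS)-5,5,8a-trimethyl-4a,5,8,8a-tetrahydronaphthalen-1(4H)-one, via ammonium dienolate 9 (not isolated), via phosphonium ylide 10 (not isolated)
Conditions: Bu4N[Ph3SiF2], CH2Cl2, −40 °C → rt
Reagents that add atoms: none
Why: Fluoride from Bu4N[Ph3SiF2] cleaves the Si–O bond of 7 and frees the cross-conjugated ammonium dienolate 9, which adds through C10 to the vinylphosphonium salt 8 (C10–C1 bond) to give ylide 10; the ylide carbon C2 then attacks the C3 aldehyde in an intramolecular Wittig reaction that forms C2=C3, closes ring A and expels Ph3PO. The closest known reaction type is the Schweizer annulation (conjugate addition of an enolate to vinyltriphenylphosphonium bromide followed by intramolecular Wittig olefination), here fed by fluoride activation of a silyl enol ether. Ring A closes by 6-exo-trig attack of the ylide on the aldehyde carbonyl through an oxaphosphetane, and within a six-membered ring only the cis alkene can form. The new quaternary stereocenter C10 is controlled by C5: the bulky 2-methyl-1-oxopropan-2-yl arm shields one face of the planar dienolate, so 8 should enter trans to it, which gives the trans ring fusion with C20 anti to H5. The step needs site selectivity for C10 and chemoselectivity of the ylide for the aldehyde: C8 is sp2 and no proton source is present to move the enolate, closure onto the C9 carbonyl would need a four-membered ring, and a non-stabilized ylide should olefinate an aldehyde much faster than it adds to the C7=C8 enone.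

Step 5
Reactants: 11 (4aS,8aS)-5,5,8a-trimethyl-4a,5,8,8a-tetrahydronaphthalen-1(4H)-one
Product: 12 (4aS,8aS)-5,5,8a-trimethyloctahydronaphthalen-1(2H)-one
Conditions: H2 (1 atm), Pd/C, EtOAc, rt
Reagents that add atoms: none
Why: Catalytic hydrogenation should saturate both the C2=C3 alkene and the C7=C8 enone double bond, and no stereocenter is formed or touched.

Step 6
Reactants: 12 (4aS,8aS)-5,5,8a-trimethyloctahydronaphthalen-1(2H)-one
Product: 14 (4aS,8aS)-5,5,8a-trimethyl-3,4,4a,5,6,7,8,8a-octahydronaphthalen-1-yl trifluoromethanesulfonate, via potassium enolate 13 (not isolated)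
Conditions: KN(SiMe3)2, THF, −78 °C; then PhNTf2, −78 → 0 °C
Reagents that add atoms: N-phenylbis(trifluoromethanesulfonimide), O=S(=O)(N(c1ccccc1)S(=O)(=O)C(F)(F)F)C(F)(F)F
Why: Enol triflate formation is regiospecific because C8 carries the only α-hydrogens of the C9 ketone (C10 is quaternary).

Step 7
Reactants: 15 methyl (S)-3-hydroxy-2-methylpropanoate
Product: 16 methyl (S)-3-[(tert-butyldimethylsilyl)oxy]-2-methylpropanoate
Conditions: TBSCl, imidazole, DMF, rt
Reagents that add atoms: tert-butyldimethylsilyl chloride, CC(C)(C)[Si](C)(C)Cl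
Why: Silylation of the primary alcohol, which leaves the stereocenter (the future C13) untouched.

Step 8
Reactants: 16 methyl (S)-3-[(tert-butyldimethylsilyl)oxy]-2-methylpropanoate
Product: 17 (S)-3-[(tert-butyldimethylsilyl)oxy]-2-methylpropanal
Conditions: i-Bu2AlH, CH2Cl2, −78 °C; then aq. potassium sodium tartrate
Reagents that add atoms: none
Why: Partial reduction of the ester stops at the aldehyde level because the tetrahedral aluminium hemiacetal survives at −78 °C, and the cold, neutral work-up should keep the α-stereocenter.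

Step 9
Reactants: 17 (S)-3-[(tert-butyldimethylsilyl)oxy]-2-methylpropanal
Product: 18 (R)-tert-butyldimethyl[(2-methylbut-3-en-1-yl)oxy]silane
Conditions: Ph3PCH3Br, KN(SiMe3)2, THF, 0 °C; then 17, −78 °C → rt
Reagents that add atoms: methyltriphenylphosphonium bromide, C[P+](c1ccccc1)(c1ccccc1)c1ccccc1.[Br-]
Why: Wittig methylenation with the non-stabilized ylide at low temperature should be faster than epimerization of the α-branched aldehyde (the descriptor changes from S to R only through the priority rules).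

Step 10
Reactants: 18 (R)-tert-butyldimethyl[(2-methylbut-3-en-1-yl)oxy]silane; 14 (4aS,8aS)-5,5,8a-trimethyl-3,4,4a,5,6,7,8,8a-octahydronaphthalen-1-yl trifluoromethanesulfonate
Product: 20 tert-butyl{[(2R)-2-methyl-4-[(4aS,8aS)-5,5,8a-trimethyl-3,4,4a,5,6,7,8,8a-octahydronaphthalen-1-yl]butyl]oxy}dimethylsilane, via alkylborane 19 (not isolated)
Conditions: 9-BBN, THF, 0 °C → rt; then 14, PdCl2(dppf), AsPh3, Cs2CO3, DMF/H2O, rt → 50 °C
Reagents that add atoms: none
Why: Anti-Markovnikov hydroboration of the terminal alkene places boron on C11, and B-alkyl Suzuki–Miyaura coupling with the enol triflate then forms the C9–C11 bond with the ring alkene fixed at C8=C9.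

Step 11
Reactants: 20 tert-butyl{[(2R)-2-methyl-4-[(4aS,8aS)-5,5,8a-trimethyl-3,4,4a,5,6,7,8,8a-octahydronaphthalen-1-yl]butyl]oxy}dimethylsilane
Product: 22 (1R,2R,4aS,8aS)-1-{(3R)-4-[(tert-butyldimethylsilyl)oxy]-3-methylbutyl}-5,5,8a-trimethyldecahydronaphthalen-2-ol, via alkylborane 21 (not isolated)
Conditions: BH3·THF, THF, 0 °C → rt; then NaOH, H2O2, 0 °C
Reagents that add atoms: hydrogen peroxide, OO
Why: In this hydroboration–oxidation the borane should add syn to the C8=C9 alkene from the α face, away from the axial C20 methyl, with boron on the less substituted C8, so that hydrogen is delivered to C9 on the α face (side chain β, as in the target) and the oxidation goes with retention.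

Step 12
Reactants: 22 (1R,2R,4aS,8aS)-1-{(3R)-4-[(tert-butyldimethylsilyl)oxy]-3-methylbutyl}-5,5,8a-trimethyldecahydronaphthalen-2-ol
Product: 23 (1R,4aS,8aS)-1-{(3R)-4-[(tert-butyldimethylsilyl)oxy]-3-methylbutyl}-5,5,8a-trimethyloctahydronaphthalen-2(1H)-one
Conditions: Dess–Martin periodinane, NaHCO3, CH2Cl2, rt
Reagents that add atoms: none
Why: Dess–Martin oxidation of the secondary alcohol gives the C8 ketone, and C9 should keep its configuration because the equatorial side chain is the stable epimer.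

Step 13
Reactants: 23 (1R,4aS,8aS)-1-{(3R)-4-[(tert-butyldimethylsilyl)oxy]-3-methylbutyl}-5,5,8a-trimethyloctahydronaphthalen-2(1H)-one
Product: 25 (1R,4aS,8aS)-1-{(3R)-4-[(tert-butyldimethylsilyl)oxy]-3-methylbutyl}-5,5,8a-trimethyl-1,4,4a,5,6,7,8,8a-octahydronaphthalen-2-yl trifluoromethanesulfonate, via potassium enolate 24 (not isolated)
Conditions: KN(SiMe3)2, THF, −78 °C; then PhNTf2, −78 → −20 °C
Reagents that add atoms: N-phenylbis(trifluoromethanesulfonimide), O=S(=O)(N(c1ccccc1)S(=O)(=O)C(F)(F)F)C(F)(F)F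
Why: Kinetic deprotonation should take place at the C7 methylene and not at the hindered C9 methine next to quaternary C10, so that enol triflate formation fixes the double bond at C7=C8.

Step 14
Reactants: 25 (1R,4aS,8aS)-1-{(3R)-4-[(tert-butyldimethylsilyl)oxy]-3-methylbutyl}-5,5,8a-trimethyl-1,4,4a,5,6,7,8,8a-octahydronaphthalen-2-yl trifluoromethanesulfonate
Product: 26 (1R,4aS,8aS)-1-[(3R)-4-hydroxy-3-methylbutyl]-5,5,8a-trimethyl-1,4,4a,5,6,7,8,8a-octahydronaphthalen-2-yl trifluoromethanesulfonate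
Conditions: HF·pyridine, THF, 0 °C → rt
Reagents that add atoms: none
Why: Desilylation by fluoride under mildly acidic conditions, to which the enol triflate is stable.

Step 15
Reactants: 26 (1R,4aS,8aS)-1-[(3R)-4-hydroxy-3-methylbutyl]-5,5,8a-trimethyl-1,4,4a,5,6,7,8,8a-octahydronaphthalen-2-yl trifluoromethanesulfonate
Product: 27 (2R)-2-methyl-4-[(1R,4aS,8aS)-5,5,8a-trimethyl-2-{[(trifluoromethyl)sulfonyl]oxy}-1,4,4a,5,6,7,8,8a-octahydronaphthalen-1-yl]butyl 2-methylpropanoate
Conditions: (i-PrCO)2O, Et3N, DMAP, CH2Cl2, 0 °C → rt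
Reagents that add atoms: 2-methylpropanoic anhydride, CC(C)C(=O)OC(=O)C(C)C
Why: DMAP-catalysed acylation of the primary alcohol installs the isobutyrate ester.

Step 16
Reactants: 27 (2R)-2-methyl-4-[(1R,4aS,8aS)-5,5,8a-trimethyl-2-{[(trifluoromethyl)sulfonyl]oxy}-1,4,4a,5,6,7,8,8a-octahydronaphthalen-1-yl]butyl 2-methylpropanoate
Product: 28 (1R,4aS,8aS)-5,5,8a-trimethyl-1-[(3R)-3-methyl-4-(2-methylpropanoyloxy)butyl]-1,4,4a,5,6,7,8,8a-octahydronaphthalene-2-carboxylic acid (target)
Conditions: Pd(OAc)2, dppf, CO (1 atm), KOAc, DMF/H2O, 60 °C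
Reagents that add atoms: carbon monoxide, [C-]#[O+]; water, O
Why: Palladium-catalysed hydroxycarbonylation of the enol triflate (oxidative addition, CO insertion, hydrolysis of the acylpalladium species) should install C17 as the free acid on C8 with the double bond held at C7=C8, under conditions that leave the isobutyrate ester intact.

**Compound list**

1 | (R)-carvone, (5R)-2-methyl-5-(prop-1-en-2-yl)cyclohex-2-en-1-one | CC1=CC[C@H](CC1=O)C(C)=C | starting material
2 | 2-methyl-1-(trimethylsilyloxy)prop-1-ene | CC(C)=CO[Si](C)(C)C | starting material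
3 | 2-methyl-2-[(1R,5R)-2-methyl-3-oxo-5-(prop-1-en-2-yl)cyclohexyl]propanal (aldehyde arm trans to isopropenyl; C10 epimers) | O=C1C(C)[C@H](C(C)(C)C=O)C[C@@H](C(C)=C)C1 | intermediate
4 | 2-[(1R,5R)-5-(1-hydroperoxy-1-methoxyethyl)-2-methyl-3-oxocyclohexyl]-2-methylpropanal | O=C1C(C)[C@H](C(C)(C)C=O)C[C@@H](C(C)(OC)OO)C1 | intermediate
5 | (1R,3R)-4-methyl-3-(2-methyl-1-oxopropan-2-yl)-5-oxocyclohexyl acetate | O=C1C(C)[C@H](C(C)(C)C=O)C[C@@H](OC(C)=O)C1 | intermediate
6 | (5R)-6-methyl-5-(2-methyl-1-oxopropan-2-yl)cyclohex-2-en-1-one (C10 epimers) | O=C1C=CC[C@@H](C(C)(C)C=O)C1C | intermediate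
7 | 2-methyl-2-[(1R)-2-methyl-3-(trimethylsilyloxy)cyclohexa-2,4-dien-1-yl]propanal | C[Si](C)(C)OC1=C(C)[C@H](C(C)(C)C=O)CC=C1 | intermediate
8 | vinyltriphenylphosphonium bromide | C=C[P+](c1ccccc1)(c1ccccc1)c1ccccc1.[Br-] | starting material
9 | tetrabutylammonium (3R)-2-methyl-3-(2-methyl-1-oxopropan-2-yl)cyclohexa-1,5-dien-1-olate | CCCC[N+](CCCC)(CCCC)CCCC.[O-]C1=C(C)[C@H](C(C)(C)C=O)CC=C1 | intermediate
10 | {2-[(1S,6S)-1-methyl-6-(2-methyl-1-oxopropan-2-yl)-2-oxocyclohex-3-en-1-yl]ethylidene}triphenylphosphorane | O=C1C=CC[C@@H](C(C)(C)C=O)[C@]1(C)CC=P(c1ccccc1)(c1ccccc1)c1ccccc1 | intermediate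
11 | (4aS,8aS)-5,5,8a-trimethyl-4a,5,8,8a-tetrahydronaphthalen-1(4H)-one | O=C1C=CC[C@H]2C(C)(C)C=CC[C@]12C | intermediate
12 | (4aS,8aS)-5,5,8a-trimethyloctahydronaphthalen-1(2H)-one | O=C1CCC[C@H]2C(C)(C)CCC[C@]12C | intermediate
13 | potassium (4aS,8aS)-5,5,8a-trimethyl-3,4,4a,5,6,7,8,8a-octahydronaphthalen-1-olate | [K+].[O-]C1=CCC[C@H]2C(C)(C)CCC[C@]12C | intermediate
14 | (4aS,8aS)-5,5,8a-trimethyl-3,4,4a,5,6,7,8,8a-octahydronaphthalen-1-yl trifluoromethanesulfonate | O=S(=O)(OC1=CCC[C@H]2C(C)(C)CCC[C@]12C)C(F)(F)F | intermediate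
15 | methyl (S)-3-hydroxy-2-methylpropanoate | OC[C@H](C)C(=O)OC | starting material
16 | methyl (S)-3-[(tert-butyldimethylsilyl)oxy]-2-methylpropanoate | CC(C)(C)[Si](C)(C)OC[C@H](C)C(=O)OC | intermediate
17 | (S)-3-[(tert-butyldimethylsilyl)oxy]-2-methylpropanal | CC(C)(C)[Si](C)(C)OC[C@H](C)C=O | intermediate
18 | (R)-tert-butyldimethyl[(2-methylbut-3-en-1-yl)oxy]silane | CC(C)(C)[Si](C)(C)OC[C@H](C)C=C | intermediate
19 | 9-{(3R)-4-[(tert-butyldimethylsilyl)oxy]-3-methylbutyl}-9-borabicyclo[3.3.1]nonane | CC(C)(C)[Si](C)(C)OC[C@H](C)CCB1C2CCCC1CCC2 | intermediate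
20 | tert-butyl{[(2R)-2-methyl-4-[(4aS,8aS)-5,5,8a-trimethyl-3,4,4a,5,6,7,8,8a-octahydronaphthalen-1-yl]butyl]oxy}dimethylsilane | CC(C)(C)[Si](C)(C)OC[C@H](C)CCC1=CCC[C@H]2C(C)(C)CCC[C@]12C | intermediate
21 | [(4aS,8aR)-1-{(3R)-4-[(tert-butyldimethylsilyl)oxy]-3-methylbutyl}-5,5,8a-trimethyldecahydronaphthalen-2-yl]borane (B on C8 and H on C9, both on the α face) | CC(C)(C)[Si](C)(C)OC[C@H](C)CC[C@H]1[C@H](B)CC[C@H]2C(C)(C)CCC[C@]12C | intermediate
22 | (1R,2R,4aS,8aS)-1-{(3R)-4-[(tert-butyldimethylsilyl)oxy]-3-methylbutyl}-5,5,8a-trimethyldecahydronaphthalen-2-ol | CC(C)(C)[Si](C)(C)OC[C@H](C)CC[C@H]1[C@H](O)CC[C@H]2C(C)(C)CCC[C@]12C | intermediate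
23 | (1R,4aS,8aS)-1-{(3R)-4-[(tert-butyldimethylsilyl)oxy]-3-methylbutyl}-5,5,8a-trimethyloctahydronaphthalen-2(1H)-one | CC(C)(C)[Si](C)(C)OC[C@H](C)CC[C@H]1C(=O)CC[C@H]2C(C)(C)CCC[C@]12C | intermediate
24 | potassium (1R,4aS,8aS)-1-{(3R)-4-[(tert-butyldimethylsilyl)oxy]-3-methylbutyl}-5,5,8a-trimethyl-1,4,4a,5,6,7,8,8a-octahydronaphthalen-2-olate | [K+].CC(C)(C)[Si](C)(C)OC[C@H](C)CC[C@H]1C([O-])=CC[C@H]2C(C)(C)CCC[C@]12C | intermediate
25 | (1R,4aS,8aS)-1-{(3R)-4-[(tert-butyldimethylsilyl)oxy]-3-methylbutyl}-5,5,8a-trimethyl-1,4,4a,5,6,7,8,8a-octahydronaphthalen-2-yl trifluoromethanesulfonate | CC(C)(C)[Si](C)(C)OC[C@H](C)CC[C@H]1C(OS(=O)(=O)C(F)(F)F)=CC[C@H]2C(C)(C)CCC[C@]12C | intermediate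
26 | (1R,4aS,8aS)-1-[(3R)-4-hydroxy-3-methylbutyl]-5,5,8a-trimethyl-1,4,4a,5,6,7,8,8a-octahydronaphthalen-2-yl trifluoromethanesulfonate | OC[C@H](C)CC[C@H]1C(OS(=O)(=O)C(F)(F)F)=CC[C@H]2C(C)(C)CCC[C@]12C | intermediate
27 | (2R)-2-methyl-4-[(1R,4aS,8aS)-5,5,8a-trimethyl-2-{[(trifluoromethyl)sulfonyl]oxy}-1,4,4a,5,6,7,8,8a-octahydronaphthalen-1-yl]butyl 2-methylpropanoate | CC(C)C(=O)OC[C@H](C)CC[C@H]1C(OS(=O)(=O)C(F)(F)F)=CC[C@H]2C(C)(C)CCC[C@]12C | intermediate
28 | (1R,4aS,8aS)-5,5,8a-trimethyl-1-[(3R)-3-methyl-4-(2-methylpropanoyloxy)butyl]-1,4,4a,5,6,7,8,8a-octahydronaphthalene-2-carboxylic acid | CC(C)C(=O)OC[C@H](C)CC[C@H]1C(C(=O)O)=CC[C@H]2C(C)(C)CCC[C@]12C | target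

**Step count**

Total step count: 16. Longest linear sequence: 13 steps (steps 1 to 6 and 10 to 16); steps 7 to 9 prepare the side-chain fragment.

**Steps most likely to fail**

Step 4 (key step). The free dienolate 9 may fragment by retro-Michael loss of the C4 arm, a process driven by aromatization of ring B, or be quenched by proton transfer before it meets 8; the ylide may also add to the C7=C8 enone in place of olefination. The fallback sets out from 6 and forms the same C2=C3 bond by metathesis. Wittig methylenation of the aldehyde (Ph3P=CH2, THF, −78 °C) should give (5R)-6-methyl-5-(2-methylbut-3-en-2-yl)cyclohex-2-en-1-one F1, which no longer carries a leaving arm that can be expelled. Kinetic deprotonation at C10 with LiN(i-Pr)2 (THF, −78 °C) and alkylation with allyl bromide trans to the C5 arm should give (5S,6S)-6-allyl-6-methyl-5-(2-methylbut-3-en-2-yl)cyclohex-2-en-1-one F2. Ring-closing metathesis (second-generation Grubbs catalyst RuCl2(=CHPh)(H2IMes)(PCy3), CH2Cl2, 40 °C) then closes ring A, and the sequence comes back to the route at 11.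

Step 3. Enolization may turn toward C6 (γ-deprotonation) and give the linear dienol ether, or the silyl triflate may activate the aldehyde toward oligomerization. The fallback sets out from 6 and avoids the dienol ether. Hydrogenation (H2, Pd/C, EtOAc) should give 2-methyl-2-[(1R)-2-methyl-3-oxocyclohexyl]propanal F3. Its thermodynamic sodium enolate (NaH, THF, trace t-BuOH, rt) should add to 8 at the more substituted C10 and close by Wittig olefination to (4aS,8aS)-5,5,8a-trimethyl-3,4,4a,5,8,8a-hexahydronaphthalen-1(2H)-one F4. Hydrogenation as in step 5 brings the sequence back to the route at 12.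

Step 1. The liberated aldehyde may react on under TiCl4 (aldol addition of a second enol silane, carbonyl-ene closure onto the isopropenyl group), and facial selectivity may erode if the temperature rises. The fallback sets out from 1 and carries the arm at the ester level. Mukaiyama–Michael addition of 1-methoxy-2-methyl-1-(trimethylsilyloxy)prop-1-ene (TiCl4, CH2Cl2, −78 °C) should give methyl 2-methyl-2-[(1R,5R)-2-methyl-3-oxo-5-(prop-1-en-2-yl)cyclohexyl]propanoate F5. Reduction of ketone and ester with LiAlH4 (THF, 0 °C) should give 2-[(1R,5R)-3-hydroxy-2-methyl-5-(prop-1-en-2-yl)cyclohexyl]-2-methylpropan-1-ol F6. Swern oxidation of both hydroxyl groups ((COCl)2, DMSO, Et3N, −78 °C) comes back to the route at 3.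

Further compounds
F1 | step 4 | (5R)-6-methyl-5-(2-methylbut-3-en-2-yl)cyclohex-2-en-1-one (C10 epimers) | O=C1C=CC[C@@H](C(C)(C)C=C)C1C
F2 | step 4 | (5S,6S)-6-allyl-6-methyl-5-(2-methylbut-3-en-2-yl)cyclohex-2-en-1-one | O=C1C=CC[C@@H](C(C)(C)C=C)[C@]1(C)CC=C
F3 | step 3 | 2-methyl-2-[(1R)-2-methyl-3-oxocyclohexyl]propanal (C10 epimers) | O=C1CCC[C@@H](C(C)(C)C=O)C1C
F4 | step 3 | (4aS,8aS)-5,5,8a-trimethyl-3,4,4a,5,8,8a-hexahydronaphthalen-1(2H)-one | O=C1CCC[C@H]2C(C)(C)C=CC[C@]12C
F5 | step 1 | methyl 2-methyl-2-[(1R,5R)-2-methyl-3-oxo-5-(prop-1-en-2-yl)cyclohexyl]propanoate (C10 epimers) | O=C1C(C)[C@H](C(C)(C)C(=O)OC)C[C@@H](C(C)=C)C1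
F6 | step 1 | 2-[(1R,5R)-3-hydroxy-2-methyl-5-(prop-1-en-2-yl)cyclohexyl]-2-methylpropan-1-ol (epimers at the carbinol and methyl-bearing ring carbons) | OC1C(C)[C@H](C(C)(C)CO)C[C@@H](C(C)=C)C1
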